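## The problem

- Target **16** is a linear trimer of three different, fully substituted acylphloroglucinol rings joined by two methylene bridges. Both bridges sit on the two equivalent nucleophilic carbons (C3, C5) of the central 2‑methylbutanoyl ring, yet the end rings differ (acetyl versus 2‑methylpropanoyl). Any union through a free one‑carbon reagent is therefore statistical.
- Each terminal ring reads C1′(CH2)–C2′(OH)–C3′(acyl)–C4′(OMe)–C5′(Me)–C6′(OH). The single methyl ether lies between the C‑methyl and the ketone. That is not the oxygen attacked when an acyl‑methylphloroglucinol is methylated (the one para to the ketone reacts), and acylating the corresponding methyl ether offers two competing ring carbons.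
- The only stereocentre is C2 of the 2‑methylbutanoyl chain (R), α to an aryl ketone. Nothing in the molecule can set or correct it, so it must be bought with acid **7** and then protected from enolisation (hot Lewis acid) and from ketene formation (acid chloride plus base).
- Methylene bridges between phloroglucinol rings are dynamic in hot base or strong acid (retro‑Michael to an o‑quinone methide and re‑addition). This would scramble the unsymmetrical trimer into symmetrical ones. With nine free phenols and three ketones, a late global deprotection is also unattractive.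
- The enabling feature: each bridge CH2 is bound to a terminal‑ring carbon C1′ that is flanked by the two phenolic hydroxyls at C2′ and C6′ and lies para to the methoxy carbon C4′. At the aldehyde oxidation level this carbon is the formyl group of a 2,6‑dihydroxybenzaldehyde. There it blocks the most nucleophilic ring carbon, ties the two ortho hydroxyls into its hydrogen bond so that only the para oxygen is methylated, and after hydride reduction becomes an o,o′‑dihydroxybenzyl alcohol that collapses to an o‑quinone methide.
- The plan therefore never uses a free one‑carbon reagent: each bridge carbon enters as the formyl carbon of a terminal ring and is converted into the bridge in the coupling itself.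

## Retrosynthesis

**16 ⇒ 13 + 6.** The bond cut is C3(central ring)–CH2 of the acetyl‑ring bridge. Cutting on the terminal side (CH2–C1′) would need a terminal nucleophile with a free C1′–H, for which no short regiocontrolled access exists. Cutting both bonds of the CH2 brings back the statistical one‑carbon condensation. The trimer falls to dimer **13** and the eleven‑carbon aldehyde **6**. The forward reaction must reduce only the aldehyde of **6** (to **14**), let it collapse to o‑quinone methide **15**, and have the single ring C–H of **13** add to it, cold and briefly, so that the first bridge and the stereocentre are untouched.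

**13 ⇒ 10 + 5.** The same cut at the other bridge, by the same operation (via **11** and **12**). The only statistical element is the two equivalent carbons of **10**; it is handled by using **10** in excess and recovering it. The 2‑methylpropanoyl ring goes on first and the acetyl ring last, because the unhindered methyl ketone is the most reducible carbonyl and should meet hydride only once.

**5 and 6 ⇒ 4.** The aryl–C(=O) bonds of the two terminal ketones are cut, so both end rings diverge from one aldehyde **4**. **4** has a single ring C–H, so the acylation cannot go to a wrong position. It must only overcome the deactivation by the formyl group, which sits meta to the reacting carbon while three oxygens activate it.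

**4 ⇒ 3 ⇒ 1.** First the O–CH3 bond is cut, then the ring–CHO bond. The formyl group of **3** directs methylation to the para oxygen, which is exactly the oxygen that ends up between C‑methyl and ketone. **1** has two equivalent ring C–H, so formylation gives one product. Three flat steps thus fix the whole substitution pattern of a hexasubstituted ring.

**10 ⇒ 8 + 9; 8 ⇒ 7.** The central aryl–acyl bond is cut at the monomer stage. Acylating after the bridges are in place would expose a bridged oligomer to the Lewis acid that cleaves such bridges. The stereocentre is purchased in **7** and only has to survive acid chloride formation and one cold acylation.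

## Roads not taken

**Alternative 1:** the obvious route. Both bonds of each bridge carbon are cut, giving **10**, formaldehyde (or an amine/formaldehyde pair) and the two nucleophilic end monomers 1‑(4,6‑dihydroxy‑2‑methoxy‑3‑methylphenyl)ethan‑1‑one A1 and 1‑(4,6‑dihydroxy‑2‑methoxy‑3‑methylphenyl)‑2‑methylpropan‑1‑one A2. The forward key step is a double hydroxymethylation or Mannich condensation. It is worse for three reasons:
- A1 and A2 have no short regiocontrolled synthesis: methylation of the acyl‑methylphloroglucinols takes the oxygen para to the ketone, and acylation of the methyl ether has two ring sites.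
- The one‑carbon reagent cannot tell A1 from A2 or one carbon of **10** from the other, so symmetrical dimers and trimers are unavoidable.
- These condensations are usually run in warm alkali, the very conditions that exchange rings.

**Alternative 2:** a [2,3]‑sigmatropic ortho‑benzylation. The C3(central)–CH2 bond is cut, but the bridge is delivered intramolecularly. The terminal ring is used as its benzyl sulfide, 1‑[2,4‑dihydroxy‑6‑methoxy‑5‑methyl‑3‑[(methylsulfanyl)methyl]phenyl]‑2‑methylpropan‑1‑one A3. It is activated to a halosulfonium salt, bound to a phenol oxygen of **10**, deprotonated to the ylide and rearranged (Sommelet–Hauser type) to the α‑methylthio dimer A4, which is then desulfurised to **13**. The attraction is a cross‑coupling that cannot homo‑couple. It is worse for four reasons: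
- Halosulfonium formation needs an electrophilic halogen source that chlorinates and oxidises free phloroglucinols.
- A4 is itself an o‑quinone methide precursor (thiolate as leaving group), so the scrambling pathway is not avoided.
- Raney nickel would have to spare three aryl ketones.
- A3 would in any case be made from aldehyde **5**, so the sequence is three steps longer per bridge.

**Alternative 3:** the stereocentre made last. The C2–H bond of the side chain is "cut": the whole trimer is assembled with an achiral (E)‑2‑methylbut‑2‑enoyl group, as enone trimer A5. The forward key step is an enantioselective C=C reduction by an ene‑reductase (Old Yellow Enzyme family) or an asymmetric hydrogenation catalyst. It is worse for three reasons: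
- The ortho hydroxyls flanking the enone would add to it in an oxa‑Michael ring closure long before the last step.
- A hexasubstituted aryl ketone of this size is far outside the substrate range of ene‑reductases.
- The stereocentre is not the hard part: it is available in one commercial compound and only has to be kept.

Key step: step 8

Assumption: the centre written CC[C@@H](C)C(=O)Ar is R (C=O > ethyl > methyl > H), and (R)‑2‑methylbutanoic acid **7** is taken as a commercial single enantiomer.

## Route

Step 1
Reactants: 1 2‑methylbenzene‑1,3,5‑triol (2‑methylphloroglucinol)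
Product: 3 2,4,6‑trihydroxy‑3‑methylbenzaldehyde, via iminium chloride 2 (not isolated)
Conditions: POCl3 (1.1 equiv), DMF (1.2 equiv), EtOAc, 0 → 23 °C; then H2O, 60 °C
Reagents that add atoms: N,N‑dimethylformamide CN(C)C=O; water O
Why: Vilsmeier–Haack formylation; the two ring C–H of 1 are equivalent so one aldehyde forms, and the iminium salt 2 is deactivated and should precipitate, which stops a second formylation before hydrolysis to 3.

Step 2
Reactants: 3 2,4,6‑trihydroxy‑3‑methylbenzaldehyde
Product: 4 2,6‑dihydroxy‑4‑methoxy‑3‑methylbenzaldehyde
Conditions: Me2SO4 (1.05 equiv), K2CO3 (1.0 equiv), DMF, 0 → 23 °C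
Reagents that add atoms: dimethyl sulfate COS(=O)(=O)OC
Why: Williamson‑type O‑methylation of the most acidic phenol; the two hydroxyls ortho to the formyl group share its intramolecular hydrogen bond and are the weaker acids and nucleophiles, so one equivalent of a hard methylating agent should take the para oxygen, which places OMe para to the future bridge carbon.

Step 3
Reactants: 4 2,6‑dihydroxy‑4‑methoxy‑3‑methylbenzaldehyde
Product: 5 2,6‑dihydroxy‑4‑methoxy‑3‑methyl‑5‑(2‑methylpropanoyl)benzaldehyde
Conditions: i‑PrCOCl (1.5 equiv), AlCl3 (4 equiv), CH2Cl2–PhNO2, 0 → 40 °C; then ice/1 M HCl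
Reagents that add atoms: 2‑methylpropanoyl chloride CC(C)C(Cl)=O
Why: Friedel–Crafts acylation at C5, the only ring C–H of 4, which is ortho to OH and OMe, para to the other OH and meta to the formyl group; the neighbouring phenol chelates aluminium to the new ketone, which should protect the methyl ether from Lewis‑acid cleavage at this temperature.

Step 4
Reactants: 4 2,6‑dihydroxy‑4‑methoxy‑3‑methylbenzaldehyde
Product: 6 3‑acetyl‑2,6‑dihydroxy‑4‑methoxy‑5‑methylbenzaldehyde
Conditions: AcCl (1.5 equiv), AlCl3 (4 equiv), CH2Cl2–PhNO2, 0 → 40 °C; then ice/1 M HCl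
Reagents that add atoms: acetyl chloride CC(Cl)=O
Why: the same Friedel–Crafts acylation at the single free ring carbon of 4 with the smaller acyl chloride, so the two end rings diverge from one intermediate.

Step 5
Reactants: 7 (2R)‑2‑methylbutanoic acid
Product: 8 (2R)‑2‑methylbutanoyl chloride
Conditions: (COCl)2 (1.05 equiv), DMF (cat.), CH2Cl2, 0 → 23 °C; volatiles removed at 0 °C, used crude
Reagents that add atoms: oxalyl chloride O=C(Cl)C(Cl)=O
Why: acid chloride formation through catalytic Vilsmeier‑type activation; no base is present, so no ketene can form and the α‑stereocentre of 7 should be carried over unchanged.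

Step 6
Reactants: 8 (2R)‑2‑methylbutanoyl chloride; 9 benzene‑1,3,5‑triol (phloroglucinol, 1.2 equiv)
Product: 10 (2R)‑2‑methyl‑1‑(2,4,6‑trihydroxyphenyl)butan‑1‑one
Conditions: AlCl3 (4 equiv), CH2Cl2–PhNO2, 0 → 23 °C; then ice/1 M HCl
Reagents that add atoms: none
Why: Friedel–Crafts acylation of phloroglucinol, whose three positions are equivalent and whose first acyl group deactivates the ring against a second; low temperature and absence of base should keep the (R)‑centre, and the enantiomeric purity is to be checked here by chiral HPLC.

Step 7
Reactants: 10 (2R)‑2‑methyl‑1‑(2,4,6‑trihydroxyphenyl)butan‑1‑one (3 equiv); 5 2,6‑dihydroxy‑4‑methoxy‑3‑methyl‑5‑(2‑methylpropanoyl)benzaldehyde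
Product: 13 (2R)‑1‑[3‑[[2,6‑dihydroxy‑4‑methoxy‑3‑methyl‑5‑(2‑methylpropanoyl)phenyl]methyl]‑2,4,6‑trihydroxyphenyl]‑2‑methylbutan‑1‑one, via benzylic alcohol 11 (not isolated), via o‑quinone methide 12 (not isolated)
Conditions: NaBH4 (0.5 equiv, slow addition), THF–MeOH (4:1), 0 → 23 °C; pH 4 buffer; excess 10 recovered
Reagents that add atoms: none
Why: borohydride should reduce only the aldehyde of 5 (the ketones are di‑ortho‑substituted vinylogous acids) to 11, whose phenolate loses hydroxide to give o‑quinone methide 12; the phenolate of 10 captures it at C3 by Michael addition and re‑aromatising tautomerisation, the known mode of formation of methylene‑bis‑acylphloroglucinols, while the excess of 10 suppresses double alkylation and slow addition keeps hydride from reducing 12.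

Step 8
Reactants: 13 (2R)‑1‑[3‑[[2,6‑dihydroxy‑4‑methoxy‑3‑methyl‑5‑(2‑methylpropanoyl)phenyl]methyl]‑2,4,6‑trihydroxyphenyl]‑2‑methylbutan‑1‑one; 6 3‑acetyl‑2,6‑dihydroxy‑4‑methoxy‑5‑methylbenzaldehyde (1.5 equiv)
Product: 16 (2R)‑1‑[3‑[(3‑acetyl‑2,6‑dihydroxy‑4‑methoxy‑5‑methylphenyl)methyl]‑5‑[[2,6‑dihydroxy‑4‑methoxy‑3‑methyl‑5‑(2‑methylpropanoyl)phenyl]methyl]‑2,4,6‑trihydroxyphenyl]‑2‑methylbutan‑1‑one, via benzylic alcohol 14 (not isolated), via o‑quinone methide 15 (not isolated)
Conditions: NaBH4 (0.6 equiv, slow addition), THF–MeOH (4:1), 0 → 23 °C; pH 4 buffer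
Reagents that add atoms: none
Why: Hydride adds to the formyl group of 6, the only carbonyl not buried between two ortho substituents as a hindered chelated ketone, to give the o,o′‑dihydroxybenzyl alcohol 14. Its phenolate expels hydroxide, dearomatising the ring to o‑quinone methide 15. The phenolate of 13 adds through its single unsubstituted ring carbon (Michael addition) and tautomerises, so both rings end aromatic and the former formyl carbon is the second bridge. The closest known reaction type is the C‑alkylation of acylphloroglucinols by o‑quinone methides released from o‑hydroxybenzyl alcohols or Mannich bases, combined with the known reductive generation of such methides from salicylaldehydes. No ring is closed and no stereocentre is formed; the (R)‑centre lies α to a ketone that is a chelated phenolate under these conditions and should not enolise at 0–23 °C. The step needs chemoselectivity (aldehyde over four ketones), site selectivity (13 has one ring C–H; O‑alkylation is reversible and drains to the C‑adduct) and cross‑selectivity (14 and 15 have no ring C–H and cannot self‑couple by substitution). It also needs the first bridge to stay intact, which the low temperature, short time, weak base and only modest excess of 6 are meant to secure. Slow addition keeps the hydride concentration low so that the carbon nucleophile and not hydride captures 15, and the excess of 6 covers the part lost to over‑reduction.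

## Compound list

1 | 2‑methylbenzene‑1,3,5‑triol (2‑methylphloroglucinol) | Cc1c(O)cc(O)cc1O | starting material
2 | N‑methyl‑N‑[(2,4,6‑trihydroxy‑3‑methylphenyl)methylidene]methanaminium chloride | C[N+](C)=Cc1c(O)cc(O)c(C)c1O.[Cl-] | intermediate (not isolated)
3 | 2,4,6‑trihydroxy‑3‑methylbenzaldehyde | O=Cc1c(O)cc(O)c(C)c1O | intermediate
4 | 2,6‑dihydroxy‑4‑methoxy‑3‑methylbenzaldehyde | COc1cc(O)c(C=O)c(O)c1C | intermediate
5 | 2,6‑dihydroxy‑4‑methoxy‑3‑methyl‑5‑(2‑methylpropanoyl)benzaldehyde | COc1c(C)c(O)c(C=O)c(O)c1C(=O)C(C)C | intermediate
6 | 3‑acetyl‑2,6‑dihydroxy‑4‑methoxy‑5‑methylbenzaldehyde | COc1c(C)c(O)c(C=O)c(O)c1C(C)=O | intermediate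
7 | (2R)‑2‑methylbutanoic acid | CC[C@@H](C)C(=O)O | starting material
8 | (2R)‑2‑methylbutanoyl chloride | CC[C@@H](C)C(=O)Cl | intermediate
9 | benzene‑1,3,5‑triol (phloroglucinol) | Oc1cc(O)cc(O)c1 | starting material
10 | (2R)‑2‑methyl‑1‑(2,4,6‑trihydroxyphenyl)butan‑1‑one | CC[C@@H](C)C(=O)c1c(O)cc(O)cc1O | intermediate
11 | 1‑[2,4‑dihydroxy‑3‑(hydroxymethyl)‑6‑methoxy‑5‑methylphenyl]‑2‑methylpropan‑1‑one | COc1c(C)c(O)c(CO)c(O)c1C(=O)C(C)C | intermediate (not isolated)
12 | 5‑hydroxy‑3‑methoxy‑2‑methyl‑6‑methylidene‑4‑(2‑methylpropanoyl)cyclohexa‑2,4‑dien‑1‑one | C=C1C(=O)C(C)=C(OC)C(C(=O)C(C)C)=C1O | intermediate (not isolated)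
13 | (2R)‑1‑[3‑[[2,6‑dihydroxy‑4‑methoxy‑3‑methyl‑5‑(2‑methylpropanoyl)phenyl]methyl]‑2,4,6‑trihydroxyphenyl]‑2‑methylbutan‑1‑one | CC[C@@H](C)C(=O)c1c(O)cc(O)c(Cc2c(O)c(C)c(OC)c(C(=O)C(C)C)c2O)c1O | intermediate
14 | 1‑[2,4‑dihydroxy‑3‑(hydroxymethyl)‑6‑methoxy‑5‑methylphenyl]ethan‑1‑one | COc1c(C)c(O)c(CO)c(O)c1C(C)=O | intermediate (not isolated)
15 | 4‑acetyl‑5‑hydroxy‑3‑methoxy‑2‑methyl‑6‑methylidenecyclohexa‑2,4‑dien‑1‑one | C=C1C(=O)C(C)=C(OC)C(C(C)=O)=C1O | intermediate (not isolated)
16 | (2R)‑1‑[3‑[(3‑acetyl‑2,6‑dihydroxy‑4‑methoxy‑5‑methylphenyl)methyl]‑5‑[[2,6‑dihydroxy‑4‑methoxy‑3‑methyl‑5‑(2‑methylpropanoyl)phenyl]methyl]‑2,4,6‑trihydroxyphenyl]‑2‑methylbutan‑1‑one | CC[C@@H](C)C(=O)c1c(O)c(Cc2c(O)c(C)c(OC)c(C(C)=O)c2O)c(O)c(Cc2c(O)c(C)c(OC)c(C(=O)C(C)C)c2O)c1O | target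

## Step count and least certain steps

Total: 8 steps. Longest linear sequence: 5 steps (1, 2, 3, 7, 8).

**Key step, step 8.**
- Two processes may defeat it. The first is interception of methide **15** by hydride, which turns the formyl carbon into a methyl group instead of a bridge. The second is ring exchange at the bridge already present, by retro‑Michael opening of **13** or **16** in the basic medium or by ipso attack of excess **15** at a bridge‑bearing carbon; this would lead to symmetrical trimers.
- The fallback separates reduction from C–C bond formation. It sets out from **6**, which is condensed with morpholine and reduced as its iminium ion (NaBH(OAc)3, 1,2‑dichloroethane, 23 °C) to the Mannich base 1‑[2,4‑dihydroxy‑6‑methoxy‑5‑methyl‑3‑(morpholin‑4‑ylmethyl)phenyl]ethan‑1‑one F1. No hydride is left when F1 is then warmed with **13** in dioxane (60–80 °C); thermal loss of morpholine releases **15** under neutral conditions and the route is rejoined at **16**.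

**Step 7.**
- The likely failures are alkylation of **10** at both equivalent carbons (a symmetrical bis‑adduct) and, as above, hydride capture of methide **12**.
- The fallback sets out from **5**: reductive amination with morpholine gives 1‑[2,4‑dihydroxy‑6‑methoxy‑5‑methyl‑3‑(morpholin‑4‑ylmethyl)phenyl]‑2‑methylpropan‑1‑one F2, which is heated with three equivalents of **10** in dioxane. No bridge exists yet, so heating cannot scramble anything, and the route is rejoined at **13**.

**Step 6.**
- The risk is erosion of enantiomeric purity, by enolisation of the aluminium‑chelated ketone or by ketene formation from **8**.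
- The fallback makes the aryl–acyl bond with a carbanion instead of a Lewis acid and sets out from **7** and **9**. **7** is coupled with N,O‑dimethylhydroxylamine (carbodiimide, N‑methylmorpholine) to (2R)‑N‑methoxy‑N,2‑dimethylbutanamide F3. **9** is converted with MOMCl/NaH into 1,3,5‑tris(methoxymethoxy)benzene F4. F4 is lithiated between two ether groups (n‑BuLi, THF, 0 °C) and added to F3 at −78 °C to give (2R)‑2‑methyl‑1‑[2,4,6‑tris(methoxymethoxy)phenyl]butan‑1‑one F5. HCl in methanol at 23 °C removes the three acetals and the route is rejoined at **10**.

**Step 3 (step 4 is the same reaction and shares the risk).**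
- The acylation may be slow on the formyl‑deactivated ring, and the Lewis acid may cleave the methyl ether once it is ortho to the new ketone.
- The fallback replaces electrophilic substitution by directed metalation and sets out from **4**. MOMCl/NaH gives 4‑methoxy‑2,6‑bis(methoxymethoxy)‑3‑methylbenzaldehyde F6. The aldehyde is masked in situ as its α‑amino alkoxide with lithium N,N,N′‑trimethylethylenediamide, and the ring C–H between OMe and OMOM is lithiated with n‑BuLi. Acylation with N‑methoxy‑N,2‑dimethylpropanamide and aqueous work‑up give 4‑methoxy‑2,6‑bis(methoxymethoxy)‑3‑methyl‑5‑(2‑methylpropanoyl)benzaldehyde F7. HCl in methanol then rejoins the route at **5**. The same detour with N‑methoxy‑N‑methylacetamide would serve step 4.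

**Step 2.**
- Selectivity may be lost through a second methylation at an ortho hydroxyl, or through C‑methylation of the phenolate at the free ring carbon.
- The fallback turns the regiochemistry into a chelation‑controlled deprotection and sets out from **3**. Exhaustive methylation (excess Me2SO4, K2CO3) gives 2,4,6‑trimethoxy‑3‑methylbenzaldehyde F8. BBr3 (2.2 equiv, CH2Cl2, −78 → 0 °C) then cleaves only the two ethers ortho to the formyl group through its boron chelate, and the route is rejoined at **4**.

## Further compounds

F1 | step 8 | 1‑[2,4‑dihydroxy‑6‑methoxy‑5‑methyl‑3‑(morpholin‑4‑ylmethyl)phenyl]ethan‑1‑one | COc1c(C)c(O)c(CN2CCOCC2)c(O)c1C(C)=O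
F2 | step 7 | 1‑[2,4‑dihydroxy‑6‑methoxy‑5‑methyl‑3‑(morpholin‑4‑ylmethyl)phenyl]‑2‑methylpropan‑1‑one | COc1c(C)c(O)c(CN2CCOCC2)c(O)c1C(=O)C(C)C
F3 | step 6 | (2R)‑N‑methoxy‑N,2‑dimethylbutanamide | CC[C@@H](C)C(=O)N(C)OC
F4 | step 6 | 1,3,5‑tris(methoxymethoxy)benzene | COCOc1cc(OCOC)cc(OCOC)c1
F5 | step 6 | (2R)‑2‑methyl‑1‑[2,4,6‑tris(methoxymethoxy)phenyl]butan‑1‑one | CC[C@@H](C)C(=O)c1c(OCOC)cc(OCOC)cc1OCOC
F6 | step 3 | 4‑methoxy‑2,6‑bis(methoxymethoxy)‑3‑methylbenzaldehyde | COCOc1cc(OC)c(C)c(OCOC)c1C=O
F7 | step 3 | 4‑methoxy‑2,6‑bis(methoxymethoxy)‑3‑methyl‑5‑(2‑methylpropanoyl)benzaldehyde | COCOc1c(C(=O)C(C)C)c(OC)c(C)c(OCOC)c1C=O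
F8 | step 2 | 2,4,6‑trimethoxy‑3‑methylbenzaldehyde | COc1cc(OC)c(C=O)c(OC)c1C
A1 | alternative 1 | 1‑(4,6‑dihydroxy‑2‑methoxy‑3‑methylphenyl)ethan‑1‑one | CC(=O)c1c(O)cc(O)c(C)c1OC
A2 | alternative 1 | 1‑(4,6‑dihydroxy‑2‑methoxy‑3‑methylphenyl)‑2‑methylpropan‑1‑one | CC(C)C(=O)c1c(O)cc(O)c(C)c1OC
A3 | alternative 2 | 1‑[2,4‑dihydroxy‑6‑methoxy‑5‑methyl‑3‑[(methylsulfanyl)methyl]phenyl]‑2‑methylpropan‑1‑one | CSCc1c(O)c(C)c(OC)c(C(=O)C(C)C)c1O
A4 | alternative 2 | (2R)‑1‑[3‑[[2,6‑dihydroxy‑4‑methoxy‑3‑methyl‑5‑(2‑methylpropanoyl)phenyl](methylsulfanyl)methyl]‑2,4,6‑trihydroxyphenyl]‑2‑methylbutan‑1‑one (both configurations at the new sulfur‑bearing carbon) | CC[C@@H](C)C(=O)c1c(O)cc(O)c(C(SC)c2c(O)c(C)c(OC)c(C(=O)C(C)C)c2O)c1O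
A5 | alternative 3 | (2E)‑1‑[3‑[(3‑acetyl‑2,6‑dihydroxy‑4‑methoxy‑5‑methylphenyl)methyl]‑5‑[[2,6‑dihydroxy‑4‑methoxy‑3‑methyl‑5‑(2‑methylpropanoyl)phenyl]methyl]‑2,4,6‑trihydroxyphenyl]‑2‑methylbut‑2‑en‑1‑one | C/C=C(\C)C(=O)c1c(O)c(Cc2c(O)c(C)c(OC)c(C(C)=O)c2O)c(O)c(Cc2c(O)c(C)c(OC)c(C(=O)C(C)C)c2O)c1O
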